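## Retrosynthetic overview
1. The enone is made last, by allylic oxidation at C15 of a 16-methylene compound. The 11α-OH comes from β-face hydride addition to an 11-ketone.
2. Ring D (C13–C16) closes by a 5-exo vinyl-radical conjugate addition of a C8 2-bromoallyl group onto a ring-C enone. The quaternary C8 is set by lactone-enolate alkylation.
3. One alkoxycarbonyl-radical 5-exo cyclisation/Giese coupling with methyl 3-oxocyclohexenecarboxylate (ring C plus C7) forms the γ-lactone (C5–C6), quaternary C10 and the C9–C10 bond. Lactonisation then closes the δ-lactone.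
4. Ring A comes from Cu-catalysed asymmetric conjugate methylation (C4) of a 3-(silyloxymethyl)cyclohexenone, followed by enolate → enol triflate → CH2OH (C20).
5. Ring order: A (purchased carbocycle) → γ-lactone → ring C attached → δ-lactone → D.

Assumptions:
- ent-Kaurane numbering is used throughout. By that numbering the target is 4R,5R,8S,9S,10R,11R,13S.
- The ligand antipode in step 3 is the one that gives 4R.
- All numbered starting materials (1, 4, 6, 8, 11, 14) are catalogue compounds.

## Route

**Step 1**
Reactants: 1, 3-methoxybenzyl alcohol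
Product: 2, 3-(hydroxymethyl)cyclohex-2-en-1-one
Conditions: n-BuLi (1 equiv), then Li, NH3(l)/THF, t-BuOH, −78 to −33 °C; then 2 M HCl, THF, rt
Reagents that add atoms: water, O
Why: Birch reduction of the lithium alkoxide (which suppresses benzylic C–O cleavage) gives the 1-methoxy-1,4-diene, and enol-ether hydrolysis with conjugation gives the enone; no stereocentre is formed.

**Step 2**
Reactants: 2
Product: 3, 3-{[(triethylsilyl)oxy]methyl}cyclohex-2-en-1-one
Conditions: TESCl, imidazole, CH2Cl2, 0 °C
Reagents that add atoms: TESCl, CC[Si](Cl)(CC)CC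
Why: Standard O-silylation masks the C19 hydroxyl against the organometallic reagents of step 3.

**Step 3**
Reactants: 3; 4, trimethylaluminium
Product: 5, (R)-3-(hydroxymethyl)-3-methylcyclohex-1-en-1-yl triflate (C4 = R; C5=C10 enol triflate; free C19-OH)
Conditions: CuTC (5 mol %), chiral biphenol-type phosphoramidite L* (10 mol %), Me3Al, Et2O, −30 °C; then MeLi, THF, Comins' reagent, −78 to 0 °C; work-up with 1 M HCl/THF
Reagents that add atoms: Me3Al, C[Al](C)C; Comins' reagent, Clc1ccc(nc1)N(S(=O)(=O)C(F)(F)F)S(=O)(=O)C(F)(F)F
Why: Ligand-controlled Cu-catalysed asymmetric conjugate addition sets quaternary C4, the regiodefined enolate (as its ate complex) is O-triflated to fix the C5=C10 alkene, and the acidic work-up removes TES.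

**Step 4**
Reactants: 5; 6, methyl chlorooxoacetate
Product: 7, methyl [(1R)-1-methyl-3-(triflyloxy)cyclohex-2-en-1-yl]methyl oxalate
Conditions: Et3N, DMAP (cat.), CH2Cl2, 0 °C
Reagents that add atoms: methyl chlorooxoacetate, COC(=O)C(=O)Cl
Why: Simple acylation of the neopentyl alcohol installs the latent alkoxycarbonyl radical, whose inner carbonyl becomes C6.

**Step 5**
Reactants: 7; 8, (tributylstannyl)methanol
Product: 9, methyl [(1R)-3-(hydroxymethyl)-1-methylcyclohex-2-en-1-yl]methyl oxalate
Conditions: Pd(PPh3)4 (5 mol %), LiCl, CuCl, DMSO/THF, 60 °C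
Reagents that add atoms: Bu3SnCH2OH, OC[Sn](CCCC)(CCCC)CCCC
Why: Stille hydroxymethylation of the unhindered enol triflate brings in C20-OH under neutral conditions that the oxalate tolerates.

**Step 6**
Reactants: 9
Product: 10, cesium 2-{[(1R)-3-(hydroxymethyl)-1-methylcyclohex-2-en-1-yl]methoxy}-2-oxoacetate
Conditions: CsOH (1.0 equiv, aq), THF, 0 °C to rt; concentrate
Reagents that add atoms: CsOH, [Cs+].[OH-]
Why: Saponification occurs selectively at the less hindered methyl-ester terminus of the mixed oxalate, which is far faster than attack at the neopentyl ester.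

**Step 7**
Reactants: 10; 11, methyl 3-oxocyclohex-1-ene-1-carboxylate
Product: 12, tetracyclic 11-keto-6,19:7,20-bis-lactone (ring A, cis γ-lactone, spiro δ-lactone, ring C; 4R,5R,10R; H-5β, H-9β, C20 α; C8-H epimers, inconsequential)
Conditions: Ir[dF(CF3)ppy]2(dtbbpy)PF6 (1 mol %), 11 (1.5 equiv), H2O (10 equiv), DME/DMF 3:1 (0.05 M), blue LEDs, 60 °C; then DBU, PhMe, 4 Å MS, 80 °C
Reagents that add atoms: 11, COC(=O)C1=CC(=O)CCC1 (CO2 and MeOH are lost; H comes from water)
Why: The cascade is oxalate photoredox oxidation, alkoxycarbonyl-radical 5-exo cyclisation, Giese addition and lactonisation, and each new centre is controlled as follows.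
- C5: the C19 tether forces the cis γ-lactone.
- C10: the tertiary radical adds to the CH terminus of the fumarate-like acceptor from the convex β-face, anti to C6 and C19.
- δ-Lactone: DBU closes it.
- C9: DBU equilibrates this centre (α to the ketone) to the epimer that places H-9 in the crowded sector between C20 and C5/C6.

**Step 8**
Reactants: 12
Product: 13, C11–C12 tert-butyldimethylsilyl enol ether of 12
Conditions: LiHMDS (1.1 equiv), THF, −78 °C; TBSOTf
Reagents that add atoms: TBSOTf, CC(C)(C)[Si](C)(C)OS(=O)(=O)C(F)(F)F
Why: Kinetic enolisation takes the most acidic and accessible C12-H, which masks the ketone, blocks C9 epimerisation and pre-installs the Saegusa handle.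

**Step 9**
Reactants: 13; 14, 2,3-dibromopropene
Product: 15, C8-(2-bromoallyl) derivative of 13 (bromoallyl β, cis to H-9; C7 α)
Conditions: LDA (1.3 equiv), THF/DMPU, −78 °C; 14, −78 to −30 °C
Reagents that add atoms: 2,3-dibromopropene, C=C(Br)CBr
Why: In this lactone-enolate alkylation C8-H is removed in preference to C5-H (flanked by two quaternary carbons), and the electrophile enters syn to pseudo-axial H-9, anti to ring C and the pseudo-axial C1 on C10, giving the cis-fused quaternary C8.

**Step 10**
Reactants: 15
Product: 16, 11-oxo-12-ene (ring-C cyclohexenone bearing the C8 2-bromoallyl group)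
Conditions: Pd(OAc)2 (1.1 equiv), MeCN/CH2Cl2, rt
Reagents that add atoms: none
Why: Saegusa–Ito oxidation of the regiodefined silyl enol ether can only give the C12=C13 enone, and the vinyl bromide is inert to Pd(II).

**Step 11**
Reactants: 16
Product: 17, pentacyclic 11-ketone with the 16-methylene bicyclo[3.2.1]octane (11-dehydro-15-deoxo-ludongnin A)
Conditions: n-Bu3SnH (syringe pump), AIBN, PhH (0.01 M), 80 °C
Reagents that add atoms: none
Why: In this 5-exo-trig vinyl-radical conjugate addition the β-oriented C8 arm can reach C13 only from the β-face, so C13 is set by the geometry of the bridge.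

**Step 12**
Reactants: 17
Product: 18, 15-deoxo-ludongnin A (11α-OH, 11R)
Conditions: NaBH4, MeOH/CH2Cl2, −20 to 0 °C
Reagents that add atoms: none
Why: In this chemoselective ketone reduction the α-face of C11 is blocked by the axial C9–C10 bond and C1H2 of the spiro ring, so hydride arrives from the β-face and gives the equatorial (also thermodynamic) 11α-alcohol; H-9 is equatorial and poorly enolisable.

**Step 13**
Reactants: 18
Product: 19, 15-hydroxy compound (15-dihydro-ludongnin A; C15 epimer inconsequential)
Conditions: SeO2 (0.5 equiv), t-BuOOH, CH2Cl2, rt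
Reagents that add atoms: SeO2, O=[Se]=O; t-BuOOH, CC(C)(C)OO
Why: SeO2 ene/[2,3] allylic oxidation can only use C15-H, because abstraction at bridgehead C13-H would need an anti-Bredt alkene.

**Step 14**
Reactants: 19
Product: 20, ludongnin A
Conditions: activated MnO2 (excess), CH2Cl2, rt
Reagents that add atoms: none
Why: MnO2 oxidises only the allylic 15-OH, leaving the hindered non-allylic 11-OH untouched.

## Compound list
1 | 3-methoxybenzyl alcohol | COc1cccc(CO)c1 | starting material
2 | 3-(hydroxymethyl)cyclohex-2-en-1-one | O=C1C=C(CO)CCC1 | intermediate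
3 | 3-{[(triethylsilyl)oxy]methyl}cyclohex-2-en-1-one | O=C1C=C(CO[Si](CC)(CC)CC)CCC1 | intermediate
4 | trimethylaluminium | C[Al](C)C | starting material
5 | (R)-3-(hydroxymethyl)-3-methylcyclohex-1-en-1-yl triflate | O=S(=O)(OC1=C[C@](C)(CO)CCC1)C(F)(F)F | intermediate
6 | methyl chlorooxoacetate | COC(=O)C(=O)Cl | starting material
7 | methyl [(1R)-1-methyl-3-(triflyloxy)cyclohex-2-enyl]methyl oxalate | O=S(=O)(OC1=C[C@](C)(COC(=O)C(=O)OC)CCC1)C(F)(F)F | intermediate
8 | (tributylstannyl)methanol | OC[Sn](CCCC)(CCCC)CCCC | starting material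
9 | methyl [(1R)-3-(hydroxymethyl)-1-methylcyclohex-2-enyl]methyl oxalate | OCC1=C[C@](C)(COC(=O)C(=O)OC)CCC1 | intermediate
10 | cesium oxalate of 9 | OCC1=C[C@](C)(COC(=O)C(=O)[O-])CCC1.[Cs+] | intermediate
11 | methyl 3-oxocyclohex-1-ene-1-carboxylate | COC(=O)C1=CC(=O)CCC1 | starting material
12 | 11-keto bis-lactone (C8 undefined) | O=C1CCCC2[C@@H]1[C@@]1(CCC[C@@]3(C)COC(=O)[C@H]31)COC2=O | intermediate
13 | C11–C12 TBS enol ether (C8 undefined) | CC(C)(C)[Si](C)(C)OC1=CCCC2[C@@H]1[C@@]1(CCC[C@@]3(C)COC(=O)[C@H]31)COC2=O | intermediate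
14 | 2,3-dibromopropene | C=C(Br)CBr | starting material
15 | C8-(2-bromoallyl) silyl enol ether | CC(C)(C)[Si](C)(C)OC1=CCC[C@@]2(CC(Br)=C)[C@@H]1[C@@]1(CCC[C@@]3(C)COC(=O)[C@H]31)COC2=O | intermediate
16 | C8-(2-bromoallyl) 11-oxo-12-ene | O=C1C=CC[C@@]2(CC(Br)=C)[C@@H]1[C@@]1(CCC[C@@]3(C)COC(=O)[C@H]31)COC2=O | intermediate
17 | 11-dehydro-15-deoxo-ludongnin A | C=C1C[C@]23C[C@H]1CC(=O)[C@H]2[C@@]1(CCC[C@@]2(C)COC(=O)[C@H]21)COC3=O | intermediate
18 | 15-deoxo-ludongnin A | C=C1C[C@]23C[C@H]1C[C@@H](O)[C@H]2[C@@]1(CCC[C@@]2(C)COC(=O)[C@H]21)COC3=O | intermediate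
19 | 15-hydroxy compound (C15 undefined) | C=C1C(O)[C@]23C[C@H]1C[C@@H](O)[C@H]2[C@@]1(CCC[C@@]2(C)COC(=O)[C@H]21)COC3=O | intermediate
20 | ludongnin A | C=C1C(=O)[C@]23C[C@H]1C[C@@H](O)[C@H]2[C@@]1(CCC[C@@]2(C)COC(=O)[C@H]21)COC3=O | target

## Totals
Total steps: 14. Longest linear sequence: 14, because every coupling partner is purchased.

## Steps most likely to fail

**1. Step 7 (radical cascade)**
- Risks: a hindered tertiary radical must add to a trisubstituted acceptor, the alkoxycarbonyl radical may be trapped before it cyclises, and C9 depends on equilibration.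
- Fallback: split the event. Trap the C10 radical with unhindered 2,2,2-trifluoroethyl acrylate, which gives the spirolactone.
- Then build ring C stepwise: C8 alkylation with 5-iodopent-1-ene, selenoxide elimination to the C8=C9 lactone, ozonolysis, and a SmI2 ketyl–olefin 6-endo cyclisation that forms C9–C11 under Felkin control from C10.
- Alkylate C8 as the alkoxide/enolate dianion and oxidise the 11-ol to enone 16 with IBX.

**2. Step 9 (C8 alkylation)**
- Risks: C8-H versus C5-H deprotonation, and facial selectivity at a congested centre.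
- Fallback: reverse the order of D-ring bond formation. Dehydrogenate 12 to the enone, carry out a Hosomi–Sakurai allylation at C13, and mask C11.
- Then form C8–C15 intramolecularly by Pd(II)-mediated oxidative cyclisation of the lactone silyl ketene acetal onto the allyl group, so the tether dictates the C8 configuration.
- Ozonolysis of the resulting 15-methylene and Eschenmoser methylenation at C16 replace steps 13–14.

**3. Step 12 (C11 configuration)**
- Risk: both faces of the bicyclo[3.2.1]octan-3-one are hindered, and exo attack would give 11β-OH.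
- Fallback: set C11 before the bridge exists, using reagent control. A CBS 1,2-reduction of enone 16 gives the 11α-allylic alcohol.
- The same vinyl-radical 5-exo cyclisation is then run onto the unactivated C12=C13 alkene, which leads directly to 18.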